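Assumption: ring A is the 6-methyl (acyl) ring and ring B the ring with the free carboxyl group. In both, C1 carries the carboxyl carbon, C2 OH, C3 CHO, C4 OH, C5 H and C6 the CH3 (ring A) or CH2O (ring B) group. The target is achiral; transient stereocentres (in 7, 8, 9, 13, 17) are carried as mixtures because all are destroyed before the target.

## Structural features

Barbatolic acid consists of two pentasubstituted benzene rings joined through one benzylic ester: the C1 carboxyl of ring A is esterified by the CH2–O group on C6 of ring B. Counted from C1, both rings carry the same sequence C2–OH, C3–CHO, C4–OH, C5–H; they differ only at C6 (CH3 or CH2O) and in the state of the C1 carboxyl (ester in ring A, free acid in ring B). With no stereocentre, the difficulty is regiochemical: five contiguous substituents per ring, with the formyl group at C3 between two hydroxyls, a position that electrophilic formylation of a resorcylate must win against C5. The fragile groups are two salicylaldehyde-type formyl groups, four phenols, and a benzylic ester that tolerates neither hydrogenolysis nor alkoxide. In ring B the free carboxyl sits ortho to the acyloxymethyl group and can close to a phthalide with loss of the ring A acid under basic or nucleophilic conditions. The feature exploited is that C1 and C6 of each ring are neighbours bearing a carboxyl carbon and an sp3 carbon, which is the substitution of the two sp carbons of a but-2-ynoate, and that the bridge links the C1 substituent of ring A to the C6 substituent of ring B, so the whole bridge lies on the alkynoate side of both rings. The remaining atoms C2–C5 are identical in both rings and correspond to one 2-substituted 1,3-dioxygenated diene used twice.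

## Logic of the disconnections

19 to 18: the O–C(CH3)3 bond of the ring B ester is cut. The carboxyl ortho to the acyloxymethyl group should be free only in the last step, and acidolysis needs no base, nucleophile or hydrogen. The gain is a ring B carboxyl that stays masked through the whole route. The demand is an acidolysis that leaves two aldehydes, four phenols and the bridge intact.

18 to 16: the C=O of each C3 formyl group is traced to the C=C of a prop-1-enyl group on C3. The formyl carbon is then a carbon substituent already in place, so no electrophilic substitution has to choose between C3 and C5. The gain is that no aldehyde is present during ring construction. The demand is an alkene cleavage that spares the electron-rich rings.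

16 to 15: the double bond is moved out of conjugation (prop-1-enyl to allyl). Allyl is a robust, non-conjugating substituent that an enolate alkylation can supply. The demand is an isomerisation that tolerates free phenols and two esters.

15 to 12 and two molecules of 6 (key disconnection): in ring A and in ring B the C1–C2 and C5–C6 bonds are cut. Both arenes disappear; what remains is the acyclic diyne diester 12, which already holds the bridge, and one cyclic diene. In one sentence: both benzene rings of 15 arise together from 12 by a twofold cycloaddition–cycloreversion with two molecules of 6. The gain is the step from two pentasubstituted arenes to a C8 diyne and a C6 diene, with ten substituent positions fixed by the ring construction. The demands are one orientation at both alkynes, reaction of both alkynes, and loss of the alkene bridge at a temperature the tert-butyl ester survives.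

12 to 10 and 11: the acyl C–O bond of the bridge is cut at a stage where both partners are small alkynes without phenols or aldehydes. The demand is an esterification that avoids conjugate addition to either ynoate.

10 to 9 to 7: the C(sp)–CO2 bond is cut (acetylide acylation) and the primary alcohol is masked as an acetal during that step.

6 to 4 to 3 to 1 and 2: the two O–Si bonds are cut in turn, then the C2–allyl bond of the 1,3-dione. The demand is enolisation of 4 at the CH2 next to the carbonyl rather than at the CH2 next to the silyloxy-bearing carbon.

## Other disconnections considered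

Alternative 1: the first idea is to cut the bridging ester between two finished rings, both traced to methyl orsellinate A1. The forward key step would be alkylation of the carboxylate of haematommic acid A2 (from A1 by Gattermann or Rieche formylation and ester cleavage) with the benzylic bromide A3 (from the tert-butyl ester series by formylation, phenol protection and radical bromination of the C6 methyl). The chosen plan is preferred because here the formyl group enters each ring by electrophilic substitution, where C5 competes with C3. The bromination of the C6 methyl must also spare the aldehyde C–H and the ring, and two separate protected lines are needed before the bridge can be made.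

Alternative 2: the rings could be kept saturated and aromatised late, cutting the C3–CHO bond at the cyclohexane-1,3-dione level. The Michael–Dieckmann product A4 would be C-formylated at C3, the only carbon between two carbonyl groups, to give A5, and A5 dehydrogenated to the ethyl ester of A2. This answers only the C3/C5 question. Dehydrogenating a tricarbonyl enol with halogen or a quinone is expected to attack C3 and the formyl group first, ring B would need a 4-oxygenated crotonate prone to β-elimination under alkoxide, and the bridge would still be formed late as in Alternative 1.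

Alternative 3: an anionic (3+3) benzannulation would cut C4–C5 and C6–C1. A 3-oxoglutarate diester would add in Michael fashion to a but-2-ynoate and the second carbanion would close onto the ynoate ester carbonyl (Claisen), giving the isophthalate A6. In this mode the ester carbon of the ynoate becomes ring carbon C4 and its alkoxy group is expelled, so a bridge built into the alkyne partner would be lost. C3 also arrives as an ester that must be reduced to the aldehyde beside the C1 ester, and a 4-acyloxybut-2-ynoate is expected to isomerise or eliminate under the basic conditions.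

Key step: step 7

## Steps

Step 1
Reactants: 1 5,5-dimethylcyclohexane-1,3-dione (dimedone); 2 allyl bromide
Product: 3 2-allyl-5,5-dimethylcyclohexane-1,3-dione
Conditions: KOH, H2O, 23 → 50 °C
Reagents that add atoms: none
Why: Classical C-alkylation of a cyclic 1,3-dione enolate; water as protic medium and the soft allylic halide favour carbon over oxygen, and the monoalkylated product is removed from further alkylation as its enolate.

Step 2
Reactants: 3 2-allyl-5,5-dimethylcyclohexane-1,3-dione
Product: 4 2-allyl-5,5-dimethyl-3-(trimethylsilyloxy)cyclohex-2-en-1-one
Conditions: TMSCl, Et3N, THF, 0 → 23 °C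
Reagents that add atoms: chlorotrimethylsilane C[Si](C)(C)Cl
Why: O-silylation of the enol of a symmetrical 1,3-dione gives a single vinylogous silyl ester; the allyl group is inert.

Step 3
Reactants: 4 2-allyl-5,5-dimethyl-3-(trimethylsilyloxy)cyclohex-2-en-1-one
Product: 6 2-allyl-5,5-dimethyl-1,3-bis(trimethylsilyloxy)cyclohexa-1,3-diene, via lithium dienolate 5 (not isolated)
Conditions: LiN(iPr)2, THF, −78 °C; then TMSCl, −78 → 23 °C
Reagents that add atoms: chlorotrimethylsilane C[Si](C)(C)Cl
Why: Kinetic deprotonation of a 3-oxy-enone occurs at the CH2 next to the carbonyl (cross-conjugated dienolate), and O-silylation of that enolate gives the 1,3-bis(silyloxy)diene; the gem-dimethyl group blocks aromatisation of the diene.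

Step 4
Reactants: 7 2-(prop-2-yn-1-yloxy)tetrahydro-2H-pyran (racemic)
Product: 9 tert-butyl 4-(tetrahydro-2H-pyran-2-yloxy)but-2-ynoate (racemic), via lithium acetylide 8 (not isolated)
Conditions: n-BuLi, THF, −78 °C; then Boc2O, −78 → 0 °C; H2O work-up
Reagents that add atoms: di-tert-butyl dicarbonate CC(C)(C)OC(=O)OC(=O)OC(C)(C)C
Why: Acylation of a lithium acetylide with Boc2O is a standard route to tert-butyl alkynoates; the acetal protects the alcohol from the base and the anhydride.

Step 5
Reactants: 9 tert-butyl 4-(tetrahydro-2H-pyran-2-yloxy)but-2-ynoate
Product: 10 tert-butyl 4-hydroxybut-2-ynoate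
Conditions: PPTS (cat.), EtOH, 50 °C
Reagents that add atoms: none
Why: Acid-catalysed transacetalisation to ethanol removes the tetrahydropyranyl group; the tert-butyl ester and the ynoate are inert to this weak acid.

Step 6
Reactants: 10 tert-butyl 4-hydroxybut-2-ynoate; 11 but-2-ynoic acid
Product: 12 tert-butyl 4-(but-2-ynoyloxy)but-2-ynoate
Conditions: DCC, DMAP (5 mol %), CH2Cl2, −20 → 0 °C
Reagents that add atoms: none
Why: Steglich esterification of a primary propargylic alcohol; low temperature and a small amount of DMAP keep conjugate addition and base-induced isomerisation of the two ynoates in check.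

Step 7
Reactants: 12 tert-butyl 4-(but-2-ynoyloxy)but-2-ynoate; 6 2-allyl-5,5-dimethyl-1,3-bis(trimethylsilyloxy)cyclohexa-1,3-diene (3 equiv)
Product: 15 tert-butyl 3-allyl-6-{[(3-allyl-2,4-dihydroxy-6-methylbenzoyl)oxy]methyl}-2,4-dihydroxybenzoate, via twofold bicyclo[2.2.2]octadiene cycloadduct 13 (not isolated), via fourfold trimethylsilyl ether 14 (not isolated)
Conditions: neat, 140 °C, sealed tube; then MeOH, PPTS (cat.), 23 °C
Reagents that add atoms: none
Why: Twofold Alder–Rickert benzannulation: each ynoate of 12 undergoes a thermal normal-electron-demand Diels–Alder addition to the s-cis-locked diene of 6 to give the bicyclo[2.2.2]octa-2,5-diene units of 13, and each unit then expels its C5(CH3)2–C6H2 bridge as 2-methylpropene in a retro-Diels–Alder step driven by aromatisation, leaving 14. The closest known reaction type is the Alder–Rickert synthesis of resorcylates from 1,3-bis(silyloxy)cyclohexa-1,3-dienes and alkynoates, here run on two alkynoates of one molecule. Ring A and ring B are each closed by a [4+2] cycloaddition that forms the C1–C2 and C5–C6 bonds of the arene, followed by a [4+2] cycloreversion; no other mode of closure is involved. No stereocentre is created in 15, and the bridgehead stereocentres of 13 vanish on aromatisation, so its diastereomers converge. The selectivity needed is orientation: the silyloxy groups at C1 and C3 of 6 both raise the HOMO coefficient at the unsubstituted terminus C4, which therefore bonds to the β carbon of each ynoate (largest LUMO coefficient), while the oxygen-bearing terminus C1 bonds to the α carbon. Hence in both rings the hydroxyl from diene C1 lies ortho to the carboxyl (arene C2), the allyl group lies between the two oxygens (arene C3) and the hydrogen lies next to CH3 or CH2O (arene C5), the pattern of the target. The allyl group sits on an internal diene carbon, and the tert-butyl ester, the bridging ester and the isolated alkenes should be inert under neutral thermal conditions; excess 6 is used so that the slower but-2-ynoate terminus also reacts. Methanolysis with a trace of acid should then free the four phenols of 14 without touching either ester.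

Step 8
Reactants: 15 tert-butyl 3-allyl-6-{[(3-allyl-2,4-dihydroxy-6-methylbenzoyl)oxy]methyl}-2,4-dihydroxybenzoate
Product: 16 tert-butyl 6-{[(2,4-dihydroxy-6-methyl-3-[(E)-prop-1-enyl]benzoyl)oxy]methyl}-2,4-dihydroxy-3-[(E)-prop-1-enyl]benzoate
Conditions: RuClH(CO)(PPh3)3 (5 mol %), toluene, 80 °C
Reagents that add atoms: none
Why: Ruthenium hydride-catalysed alkene isomerisation (hydrometalation and β-hydride elimination) should move both double bonds into conjugation with the rings, as known for 2-allylphenols; the E isomer is expected, and the geometry is irrelevant because the alkene is cleaved next.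

Step 9
Reactants: 16 tert-butyl 6-{[(2,4-dihydroxy-6-methyl-3-[(E)-prop-1-enyl]benzoyl)oxy]methyl}-2,4-dihydroxy-3-[(E)-prop-1-enyl]benzoate
Product: 18 tert-butyl 3-formyl-6-{[(3-formyl-2,4-dihydroxy-6-methylbenzoyl)oxy]methyl}-2,4-dihydroxybenzoate, via twofold ozonide 17 (not isolated)
Conditions: O3 (2 equiv, to consumption of 16), CH2Cl2, −78 °C; then PPh3, −78 → 23 °C
Reagents that add atoms: ozone [O-][O+]=O
Why: Ozonolysis by the Criegee mechanism with reductive work-up turns each aryl prop-1-enyl group into an aryl aldehyde; at −78 °C the styrene-type alkenes should react much faster than the ester-bearing, hydrogen-bonded resorcinol rings.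

Step 10
Reactants: 18 tert-butyl 3-formyl-6-{[(3-formyl-2,4-dihydroxy-6-methylbenzoyl)oxy]methyl}-2,4-dihydroxybenzoate
Product: 19 barbatolic acid (3-formyl-6-{[(3-formyl-2,4-dihydroxy-6-methylbenzoyl)oxy]methyl}-2,4-dihydroxybenzoic acid)
Conditions: TFA/CH2Cl2 (1:4), 0 → 23 °C
Reagents that add atoms: none
Why: Acidolysis of the tert-butyl ester by alkyl–oxygen cleavage releases the acid without base or nucleophile; the benzylic C–O bond of the bridge is meta to both hydroxyls of ring B and flanked by electron-poor positions, so it should not ionise, and aldehydes and phenols are inert to the acid.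

## Compound list

1 | 5,5-dimethylcyclohexane-1,3-dione (dimedone) | CC1(C)CC(=O)CC(=O)C1 | starting material
2 | allyl bromide | C=CCBr | starting material
3 | 2-allyl-5,5-dimethylcyclohexane-1,3-dione | C=CCC1C(=O)CC(C)(C)CC1=O | intermediate
4 | 2-allyl-5,5-dimethyl-3-(trimethylsilyloxy)cyclohex-2-en-1-one | C=CCC1=C(O[Si](C)(C)C)CC(C)(C)CC1=O | intermediate
5 | lithium 2-allyl-5,5-dimethyl-3-(trimethylsilyloxy)cyclohexa-1,3-dien-1-olate | [Li+].[O-]C1=CC(C)(C)CC(O[Si](C)(C)C)=C1CC=C | intermediate
6 | 2-allyl-5,5-dimethyl-1,3-bis(trimethylsilyloxy)cyclohexa-1,3-diene | C=CCC1=C(O[Si](C)(C)C)CC(C)(C)C=C1O[Si](C)(C)C | intermediate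
7 | 2-(prop-2-yn-1-yloxy)tetrahydro-2H-pyran (racemic) | C#CCOC1CCCCO1 | starting material
8 | lithium acetylide of 7 (racemic) | [Li]C#CCOC1CCCCO1 | intermediate
9 | tert-butyl 4-(tetrahydro-2H-pyran-2-yloxy)but-2-ynoate (racemic) | CC(C)(C)OC(=O)C#CCOC1CCCCO1 | intermediate
10 | tert-butyl 4-hydroxybut-2-ynoate | CC(C)(C)OC(=O)C#CCO | intermediate
11 | but-2-ynoic acid | CC#CC(=O)O | starting material
12 | tert-butyl 4-(but-2-ynoyloxy)but-2-ynoate | CC#CC(=O)OCC#CC(=O)OC(C)(C)C | intermediate
13 | twofold bicyclo[2.2.2]octa-2,5-diene cycloadduct of 12 and 6 (mixture of diastereomers) | CC1=C(C(=O)OCC3=C(C(=O)OC(C)(C)C)C4(O[Si](C)(C)C)CC(C)(C)C3C(O[Si](C)(C)C)=C4CC=C)C2(O[Si](C)(C)C)CC(C)(C)C1C(O[Si](C)(C)C)=C2CC=C | intermediate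
14 | fourfold trimethylsilyl ether of 15 | Cc1cc(O[Si](C)(C)C)c(CC=C)c(O[Si](C)(C)C)c1C(=O)OCc1cc(O[Si](C)(C)C)c(CC=C)c(O[Si](C)(C)C)c1C(=O)OC(C)(C)C | intermediate
15 | tert-butyl 3-allyl-6-{[(3-allyl-2,4-dihydroxy-6-methylbenzoyl)oxy]methyl}-2,4-dihydroxybenzoate | Cc1cc(O)c(CC=C)c(O)c1C(=O)OCc1cc(O)c(CC=C)c(O)c1C(=O)OC(C)(C)C | intermediate
16 | tert-butyl 6-{[(2,4-dihydroxy-6-methyl-3-[(E)-prop-1-enyl]benzoyl)oxy]methyl}-2,4-dihydroxy-3-[(E)-prop-1-enyl]benzoate | Cc1cc(O)c(/C=C/C)c(O)c1C(=O)OCc1cc(O)c(/C=C/C)c(O)c1C(=O)OC(C)(C)C | intermediate
17 | twofold ozonide (bis-1,2,4-trioxolane) of 16 (mixture of diastereomers) | Cc1cc(O)c(C2OC(C)OO2)c(O)c1C(=O)OCc1cc(O)c(C2OC(C)OO2)c(O)c1C(=O)OC(C)(C)C | intermediate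
18 | tert-butyl 3-formyl-6-{[(3-formyl-2,4-dihydroxy-6-methylbenzoyl)oxy]methyl}-2,4-dihydroxybenzoate | Cc1cc(O)c(C=O)c(O)c1C(=O)OCc1cc(O)c(C=O)c(O)c1C(=O)OC(C)(C)C | intermediate
19 | barbatolic acid | Cc1cc(O)c(C=O)c(O)c1C(=O)OCc1cc(O)c(C=O)c(O)c1C(=O)O | target

## Step count and least certain steps

Total step count: 10. Longest linear sequence: 7 steps (steps 4, 5, 6, 7, 8, 9, 10; the diene branch, steps 1, 2, 3 followed by 7 to 10, is equally long).

Step 7 (key step). Most likely to go wrong: incomplete cycloaddition at the less electrophilic but-2-ynoate terminus, so that mono-annulated material accumulates, together with thermal loss of 2-methylpropene from the tert-butyl ester at the temperature that the cycloreversion needs. Fallback (sets out from 12, returns at 15): the cyclic diene is replaced by an open-chain 1,3-bis(silyloxy)diene, so that aromatisation occurs by elimination at room temperature and no cycloreversion is required. Commercial ethyl 2-allyl-3-oxobutanoate F1 would be O-silylated (TMSCl, Et3N) to ethyl 2-allyl-3-(trimethylsilyloxy)but-2-enoate F2, then deprotonated and silylated (LiN(iPr)2, TMSCl, THF, −78 °C) to 2-allyl-1-ethoxy-1,3-bis(trimethylsilyloxy)buta-1,3-diene F3. Diels–Alder addition of F3 (3 equiv) to 12 in toluene at 100–110 °C should give, with the same orientation, the twofold cyclohexa-1,4-diene cycloadduct F4, and MeOH/PPTS at 23 °C should split off ethanol and the silyl groups to give 15.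

Step 10. Most likely to go wrong: attack of the liberated carboxyl group on the neighbouring benzylic carbon (phthalide closure with expulsion of the ring A acid) during prolonged exposure to strong acid, or alkylation of C5 of either ring by the tert-butyl cation. Fallback (sets out from 18, returns at 19): an aprotic, buffered silyl transfer replaces the protic acidolysis. TMSOTf and 2,6-lutidine in CH2Cl2 at 0 °C should convert the tert-butyl ester into the trimethylsilyl ester with loss of 2-methylpropene while silylating the phenols, giving the fivefold trimethylsilyl derivative F7, and brief methanolysis at 0 °C should then release 19 under near-neutral conditions.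

Step 9. Most likely to go wrong: oxidation of the dihydroxyarene rings by ozone once the alkenes are consumed, or oxidation of the new salicylaldehydes by peroxidic intermediates. Fallback (sets out from 16, returns at 18): cleavage in two stages with an oxidant that does not attack arenes. Dihydroxylation with OsO4 (cat.) and N-methylmorpholine N-oxide in acetone/H2O should give the tetraol F6, and glycol cleavage with Pb(OAc)4 in CH2Cl2 at 0 °C should give 18. Periodate is avoided because ortho-hydroxybenzylic alcohols are prone to Adler–Becker oxidation.

Step 8. Most likely to go wrong: addition of an ortho hydroxyl across the alkene (closure to a 2-methyl-2,3-dihydrobenzofuran), or stalling after migration of only one of the two double bonds because the chelating phenols inhibit the catalyst. Fallback (sets out from 14, returns at 16): the isomerisation is moved to the silyl-protected stage. 14 would be freed from excess 6 by evaporation under vacuum instead of being methanolysed, and treated with RuClH(CO)(PPh3)3 in toluene at 80 °C to give the bis[(E)-prop-1-enyl] fourfold trimethylsilyl ether F5. MeOH/PPTS at 23 °C should then give 16.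

## Further compounds

F1 | step 7 | ethyl 2-allyl-3-oxobutanoate (racemic, commercial) | CCOC(=O)C(CC=C)C(C)=O
F2 | step 7 | ethyl 2-allyl-3-(trimethylsilyloxy)but-2-enoate (E/Z mixture) | CCOC(=O)C(CC=C)=C(C)O[Si](C)(C)C
F3 | step 7 | 2-allyl-1-ethoxy-1,3-bis(trimethylsilyloxy)buta-1,3-diene (E/Z mixture) | C=C(O[Si](C)(C)C)C(CC=C)=C(OCC)O[Si](C)(C)C
F4 | step 7 | twofold cyclohexa-1,4-diene cycloadduct of 12 and F3 (mixture of diastereomers) | CC1=C(C(=O)OCC2=C(C(=O)OC(C)(C)C)C(OCC)(O[Si](C)(C)C)C(CC=C)=C(O[Si](C)(C)C)C2)C(OCC)(O[Si](C)(C)C)C(CC=C)=C(O[Si](C)(C)C)C1
F5 | step 8 | fourfold trimethylsilyl ether of 16 | Cc1cc(O[Si](C)(C)C)c(/C=C/C)c(O[Si](C)(C)C)c1C(=O)OCc1cc(O[Si](C)(C)C)c(/C=C/C)c(O[Si](C)(C)C)c1C(=O)OC(C)(C)C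
F6 | step 9 | tert-butyl 3-(1,2-dihydroxypropyl)-6-{[(3-(1,2-dihydroxypropyl)-2,4-dihydroxy-6-methylbenzoyl)oxy]methyl}-2,4-dihydroxybenzoate (mixture of diastereomers) | Cc1cc(O)c(C(O)C(C)O)c(O)c1C(=O)OCc1cc(O)c(C(O)C(C)O)c(O)c1C(=O)OC(C)(C)C
F7 | step 10 | fivefold trimethylsilyl derivative of 19 (trimethylsilyl ester, four trimethylsilyl ethers) | Cc1cc(O[Si](C)(C)C)c(C=O)c(O[Si](C)(C)C)c1C(=O)OCc1cc(O[Si](C)(C)C)c(C=O)c(O[Si](C)(C)C)c1C(=O)O[Si](C)(C)C
A1 | alternative 1 | methyl orsellinate (methyl 2,4-dihydroxy-6-methylbenzoate) | COC(=O)c1c(C)cc(O)cc1O
A2 | alternative 1 | haematommic acid (3-formyl-2,4-dihydroxy-6-methylbenzoic acid) | Cc1cc(O)c(C=O)c(O)c1C(=O)O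
A3 | alternative 1 | tert-butyl 6-(bromomethyl)-3-formyl-2,4-bis(methoxymethoxy)benzoate | COCOc1cc(CBr)c(C(=O)OC(C)(C)C)c(OCOC)c1C=O
A4 | alternative 2 | ethyl 6-methyl-2,4-dioxocyclohexane-1-carboxylate (mixture of stereoisomers and tautomers) | CCOC(=O)C1C(C)CC(=O)CC1=O
A5 | alternative 2 | ethyl 3-formyl-6-methyl-2,4-dioxocyclohexane-1-carboxylate (mixture of stereoisomers and tautomers) | CCOC(=O)C1C(C)CC(=O)C(C=O)C1=O
A6 | alternative 3 | dimethyl 2,4-dihydroxy-6-methylbenzene-1,3-dicarboxylate | COC(=O)c1c(C)cc(O)c(C(=O)OC)c1O
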